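**Retrosynthetic overview**

- The strategy rests on the C1–C7 glycol: the fully substituted carbinol C1 (oxygen cis to the C6 and C2 oxygens) and its C7H2–O arm are read as a syn-dihydroxylated exocyclic C1=C7 alkene on the cyclohexene ring, whose C2, C5, C6 oxygens and C3=C4 bond form the all-trans pattern of conduritol B.
- 14 ⇐ 13 by benzoylation of the primary C7–OH; 13 ⇐ 11 by hydroxyl-directed OsO4–TMEDA dihydroxylation (C1–O and C7–O bonds, C1 stereocenter).
- 11 ⇐ 7 (C2-symmetric conduritol B 1,4-dibenzoate) by mono-silylation, oxidation, CH2Br2–Zn–TiCl4 methylenation and desilylation.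
- 7 ⇐ 5 (conduritol B) ⇐ L-chiro-inositol 1, through the bis(butane-2,3-diacetal) 3 and olefination of its trans-diaxial 1,6-diol.
- Ring order: the only carbocycle is carried intact from 1; no ring of the target is formed in the route (two dioxane rings and an osmate chelate are temporary).

Key step: step 9

Remark: compounds 7–14 carry the target numbering (C1 = carbinol carbon bearing C7, C2–OBz, C3=C4, C5–OBz, C6–OH) and 1–5 the inositol or conduritol numbering; it is assumed that diacetal formation on 1 takes up the two trans-diequatorial pairs O2/O3 and O4/O5, the normal preference of this protecting group.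

**Route**

Step 1
Reactants: 1 L-chiro-inositol; 2 butane-2,3-dione
Product: 3 1L-2,3:4,5-bis-O-(2,3-dimethoxybutane-2,3-diyl)-chiro-inositol (free trans-diaxial 1,6-diol)
Conditions: butane-2,3-dione (2.5 equiv), HC(OMe)3, camphor-10-sulfonic acid (cat.), MeOH, reflux
Reagents that add atoms: butane-2,3-dione, CC(=O)C(C)=O; methanol, CO
Why: Acid-catalysed butane-2,3-diacetal formation is under thermodynamic control and selects vicinal trans-diequatorial diols, so the four contiguous equatorial hydroxyls should be taken up pairwise as two trans-fused dioxanes whose acetal centers are fixed by the axial, anomerically stabilised methoxy groups, while the trans-diaxial 1,6-diol stays free.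

Step 2
Reactants: 3 bis-diacetal 1,6-diol
Product: 4 conduritol B 1,2:3,4-bis(butane-2,3-diacetal)
Conditions: PPh3, imidazole, I2, toluene, reflux
Reagents that add atoms: none
Why: Garegg–Samuelsson deoxygenative olefination, in which PPh3/I2 turn the two hydroxyls into oxyphosphonium leaving groups and the antiperiplanar diaxial C–O bonds are lost by iodide-mediated reductive anti-elimination with formation of two P=O bonds, under conditions that leave the diacetals intact and create no stereocenter.

Step 3
Reactants: 4 conduritol B bis-diacetal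
Product: 5 conduritol B, (1R,2S,3S,4R)-cyclohex-5-ene-1,2,3,4-tetrol
Conditions: TFA/H2O (9:1), rt
Reagents that add atoms: none
Why: Acid hydrolysis of the two diacetals breaks only acetal C–O bonds, so the tetraol should be released with its four carbinol stereocenters untouched.

Step 4
Reactants: 5 conduritol B; 6 benzoyl chloride
Product: 7 1,4-di-O-benzoylconduritol B, (1R,4R,5R,6R)-5,6-dihydroxycyclohex-2-ene-1,4-diyl dibenzoate
Conditions: BzCl (2.1 equiv), pyridine, −40 → 0 °C
Reagents that add atoms: benzoyl chloride, O=C(Cl)c1ccccc1
Why: Regioselective acylation, since each allylic hydroxyl has a single oxygenated neighbour and is the less hindered and more acidic one, and its benzoylation deactivates the adjacent internal hydroxyl, so two equivalents of BzCl at low temperature should favour the C2-symmetric 1,4-diester (regioisomers can be returned to 5 by methanolysis).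

Step 5
Reactants: 7 conduritol B 1,4-dibenzoate
Product: 8 mono-TBS ether of 7 (C6–OTBS, C1–OH free, C2 and C5 benzoates)
Conditions: TBSOTf (1.0 equiv), 2,6-lutidine, CH2Cl2, −78 °C
Reagents that add atoms: tert-butyldimethylsilyl triflate, CC(C)(C)[Si](C)(C)OS(=O)(=O)C(F)(F)F
Why: Silylation of one of the two homotopic hydroxyls of a C2-symmetric diol gives the same compound whichever oxygen reacts, the bulky silyl group slows a second silylation next to it, and the cold, hindered-base conditions should prevent benzoate migration.

Step 6
Reactants: 8 mono-TBS ether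
Product: 9 C1 ketone (6-silyloxy-2,5-bis(benzoyloxy)cyclohex-3-en-1-one, used without chromatography)
Conditions: Dess–Martin periodinane, CH2Cl2, 0 °C → rt
Reagents that add atoms: none
Why: Dess–Martin oxidation converts the single free secondary alcohol to the ketone under non-basic conditions, which should avoid enolisation at C2 and β-elimination of the C5 benzoate.

Step 7
Reactants: 9 C1 ketone
Product: 10 C1-methylidene TBS ether (exocyclic C1=C7)
Conditions: CH2Br2, Zn, TiCl4 (reagent pre-formed in THF), CH2Cl2, 0 °C → rt
Reagents that add atoms: dibromomethane, BrCBr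
Why: Takai–Lombardo methylenation, in which the geminal dizinc reagent CH2(ZnBr)2 activated by TiCl4 is nucleophilic but non-basic and selective for ketones over esters, so the hindered, base-sensitive ketone should give the exocyclic alkene without epimerisation at C2 or C6 and without loss of benzoate.

Step 8
Reactants: 10 C1-methylidene TBS ether
Product: 11 (1R,4R,5R)-5-hydroxy-6-methylidenecyclohex-2-ene-1,4-diyl dibenzoate (target numbering: C1=C7H2, C2 and C5 benzoates, free C6–OH)
Conditions: HF·pyridine, pyridine, THF, 0 °C → rt
Reagents that add atoms: none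
Why: Fluoride cleavage of the silyl ether under buffered, weakly acidic conditions should free the directing C6 hydroxyl without benzoate migration or allylic transposition.

Step 9
Reactants: 11 6-methylidene conduritol 2,5-dibenzoate
Product: 13 C1/C6/C7-triol 2,5-dibenzoate (C1–OH cis to C6–OH and to C2–OBz), via TMEDA-chelated osmate ester 12 (not isolated)
Conditions: OsO4 (1.05 equiv), TMEDA (1.1 equiv), CH2Cl2, −78 °C; then HCl, MeOH, rt
Reagents that add atoms: osmium tetroxide, O=[Os](=O)(=O)=O
Why: OsO4 and TMEDA form the chelate OsO4(TMEDA), whose electron-rich oxo ligands accept a hydrogen bond from the allylic C6 hydroxyl of 11, and the bound reagent adds [3+2] across the adjacent exocyclic C1=C7 bond on the face that carries this hydroxyl to give the TMEDA-chelated hexavalent osmium glycolate 12, which does not turn over and is cleaved by HCl in methanol to 13 and OsO2Cl2(TMEDA). The closest known reaction type is the hydrogen-bond-directed syn dihydroxylation of cyclic and acyclic allylic alcohols with stoichiometric OsO4–TMEDA in CH2Cl2 at low temperature. The two new bonds are C1–O and C7–O, and no ring of the product is closed (the five-membered osmate chelate is temporary). The one new stereocenter, C1, is controlled by the C6 carbinol: the C1 oxygen is delivered cis to C6–OH and therefore cis to the C2 benzoate, with C7 trans. The step needs this face selectivity against the steric bias of the C2 benzoate, which the hydrogen bond should secure in a non-coordinating solvent at −78 °C where undirected osmylation is slow, and in the all-equatorial half-chair the C2 ester lies near the alkene plane and does not screen the lower face. It also needs chemoselectivity over C3=C4, which is secured by the more electron-rich and exposed 1,1-disubstituted exocyclic alkene, by the deactivation of the ring alkene by two allylic benzoates and its lack of a free allylic hydroxyl, and by the use of one equivalent of OsO4.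

Step 10
Reactants: 13 triol dibenzoate; 6 benzoyl chloride
Product: 14 [(1S,2R,5R,6S)-2,5-bis(benzoyloxy)-1,6-dihydroxycyclohex-3-en-1-yl]methyl benzoate (target)
Conditions: BzCl (1.05 equiv), 2,4,6-collidine, CH2Cl2, −40 → 0 °C
Reagents that add atoms: benzoyl chloride, O=C(Cl)c1ccccc1
Why: Chemoselective acylation, since with one equivalent of BzCl and a hindered pyridine base at low temperature the primary C7 hydroxyl should react well ahead of the secondary C6 hydroxyl (flanked by a quaternary carbon and a benzoate) and the tertiary C1 hydroxyl.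

**Compound list**

1 | L-chiro-inositol (1L-1,2,4/3,5,6-cyclohexanehexol) | O[C@H]1[C@@H](O)[C@H](O)[C@@H](O)[C@H](O)[C@@H]1O | starting material
2 | butane-2,3-dione | CC(=O)C(C)=O | starting material
3 | 1L-2,3:4,5-bis-O-(2,3-dimethoxybutane-2,3-diyl)-chiro-inositol (two trans-fused dioxanes, axial OMe, free trans-diaxial 1,6-diol) | O[C@H]1[C@H]2O[C@](C)(OC)[C@@](C)(OC)O[C@@H]2[C@H]3O[C@](C)(OC)[C@@](C)(OC)O[C@@H]3[C@@H]1O | intermediate
4 | conduritol B 1,2:3,4-bis(butane-2,3-diacetal) | C1=C[C@H]2O[C@](C)(OC)[C@@](C)(OC)O[C@@H]2[C@H]3O[C@](C)(OC)[C@@](C)(OC)O[C@@H]31 | intermediate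
5 | conduritol B, (1R,2S,3S,4R)-cyclohex-5-ene-1,2,3,4-tetrol | C1=C[C@@H](O)[C@H](O)[C@@H](O)[C@@H]1O | intermediate
6 | benzoyl chloride | O=C(Cl)c1ccccc1 | starting material
7 | 1,4-di-O-benzoylconduritol B, (1R,4R,5R,6R)-5,6-dihydroxycyclohex-2-ene-1,4-diyl dibenzoate | O[C@H]1[C@H](OC(=O)c2ccccc2)C=C[C@@H](OC(=O)c2ccccc2)[C@@H]1O | intermediate
8 | mono-TBS ether of 7 (C6–OTBS, C1–OH) | O[C@H]1[C@H](OC(=O)c2ccccc2)C=C[C@@H](OC(=O)c2ccccc2)[C@@H]1O[Si](C)(C)C(C)(C)C | intermediate
9 | C1 ketone (C2 and C5 benzoates, C6–OTBS) | O=C1[C@H](OC(=O)c2ccccc2)C=C[C@@H](OC(=O)c2ccccc2)[C@@H]1O[Si](C)(C)C(C)(C)C | intermediate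
10 | C1-methylidene TBS ether | C=C1[C@H](OC(=O)c2ccccc2)C=C[C@@H](OC(=O)c2ccccc2)[C@@H]1O[Si](C)(C)C(C)(C)C | intermediate
11 | (1R,4R,5R)-5-hydroxy-6-methylidenecyclohex-2-ene-1,4-diyl dibenzoate (key-step precursor) | C=C1[C@H](OC(=O)c2ccccc2)C=C[C@@H](OC(=O)c2ccccc2)[C@@H]1O | intermediate
12 | TMEDA-chelated hexavalent osmium glycolate of the C1/C7 diol (not isolated) | C[N+]1(C)CC[N+](C)(C)[Os-2]12(=O)(=O)OC[C@@]1(O2)[C@H](OC(=O)c3ccccc3)C=C[C@@H](OC(=O)c3ccccc3)[C@@H]1O | intermediate
13 | C1/C6/C7-triol 2,5-dibenzoate, (1S,2R,5R,6S) in target numbering (key-step product) | OC[C@@]1(O)[C@H](OC(=O)c2ccccc2)C=C[C@@H](OC(=O)c2ccccc2)[C@@H]1O | intermediate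
14 | [(1S,2R,5R,6S)-2,5-bis(benzoyloxy)-1,6-dihydroxycyclohex-3-en-1-yl]methyl benzoate | O=C(OC[C@@]1(O)[C@H](OC(=O)c2ccccc2)C=C[C@@H](OC(=O)c2ccccc2)[C@@H]1O)c1ccccc1 | target

**Step count and risks**

Total step count: 10. Longest linear sequence: 10 steps (1 → 14).

Steps most likely to fail:

1. Step 9. The hydrogen-bonded delivery may not outweigh steric approach control, giving poor facial selectivity at C1, or the ring alkene may be osmylated in competition. Fallback (sets out from 11, returns at 14): VO(acac)2 (cat.) and tert-butyl hydroperoxide in CH2Cl2 should epoxidise the exocyclic alkene through a vanadate ester of the C6 hydroxyl. This delivers the peroxide oxygen to the same face by a covalent instead of a hydrogen-bonded tether and should give the spiro-epoxide F1 (oxirane oxygen on C1 cis to C6–OH). Opening of F1 at the unhindered C7 methylene with benzoic acid and Ti(OiPr)4 then installs the C7 benzoate and leaves the C1 hydroxyl with its configuration, which is the target 14.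

2. Step 4. Acylation may not discriminate the allylic from the internal hydroxyls, leading to regioisomeric dibenzoates and over-acylation. Fallback (sets out from 1, returns at 7): the two kinds of oxygen are told apart by construction instead of by rate. Acetonation of 1 (2,2-dimethoxypropane, TsOH, DMF) should take up the two cis-diols as 1,2:5,6-di-O-isopropylidene-L-chiro-inositol F2. The free 3,4-diol is etherified (NaH, 4-methoxybenzyl chloride, DMF) to the bis-PMB ether F3. Aqueous acetic acid removes the acetonides to give tetraol F4. The equatorial hydroxyl of each cis-diol is then benzoylated by way of its stannylene acetal (Bu2SnO, then BzCl) to give the 2,5-dibenzoate F5. PPh3/imidazole/I2 olefination of the trans-diaxial 1,6-diol gives the protected conduritol B F6, and DDQ in wet CH2Cl2 removes the PMB groups to reach 7.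

3. Step 7. Enolisation of the ketone toward C2 (loss of configuration) or elimination of benzoic acid with aromatisation may outrun methylenation of the hindered carbonyl group. Fallback (sets out from 9, returns at 11): a two-stage Peterson olefination replaces the titanium reagent. Addition of the weakly basic organocerium reagent from Me3SiCH2Li and CeCl3 (THF, −78 °C) to the ketone should give the β-hydroxysilane F7 (C1 configuration not controlled and removed in the next operation). Aqueous HF in MeCN then brings about both the acid-type elimination to the exocyclic alkene and the cleavage of the TBS ether, giving 11 directly.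

**Further compounds**

F1 | step 9 | spiro-epoxide of 11 (C1–C7 oxirane, oxygen on C1 cis to C6–OH) | C1O[C@@]12[C@H](OC(=O)c3ccccc3)C=C[C@@H](OC(=O)c3ccccc3)[C@@H]2O
F2 | step 4 | 1,2:5,6-di-O-isopropylidene-L-chiro-inositol | CC1(C)O[C@H]2[C@@H](O1)[C@H](O)[C@@H](O)[C@@H]3OC(C)(C)O[C@H]23
F3 | step 4 | 1,2:5,6-di-O-isopropylidene-3,4-bis-O-(4-methoxybenzyl)-L-chiro-inositol | CC1(C)O[C@H]2[C@@H](O1)[C@H](OCc4ccc(OC)cc4)[C@@H](OCc4ccc(OC)cc4)[C@@H]3OC(C)(C)O[C@H]23
F4 | step 4 | 3,4-bis-O-(4-methoxybenzyl)-L-chiro-inositol | O[C@H]1[C@@H](O)[C@H](OCc2ccc(OC)cc2)[C@@H](OCc2ccc(OC)cc2)[C@H](O)[C@@H]1O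
F5 | step 4 | 2,5-di-O-benzoyl-3,4-bis-O-(4-methoxybenzyl)-L-chiro-inositol | O[C@H]1[C@@H](OC(=O)c2ccccc2)[C@H](OCc2ccc(OC)cc2)[C@@H](OCc2ccc(OC)cc2)[C@H](OC(=O)c2ccccc2)[C@@H]1O
F6 | step 4 | 1,4-di-O-benzoyl-2,3-bis-O-(4-methoxybenzyl)conduritol B | C1=C[C@@H](OC(=O)c2ccccc2)[C@H](OCc2ccc(OC)cc2)[C@@H](OCc2ccc(OC)cc2)[C@@H]1OC(=O)c1ccccc1
F7 | step 7 | C1 β-hydroxysilane from 9 (C1 carbinol bearing CH2SiMe3, either C1 epimer) | C[Si](C)(C)CC1(O)[C@H](OC(=O)c2ccccc2)C=C[C@@H](OC(=O)c2ccccc2)[C@@H]1O[Si](C)(C)C(C)(C)C
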